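Its constants were drawn at random within sensible limits.

An easy step first: I follow the rate of the plain, unassisted reaction of the starting material with the partner in Thursday's flask, where the starting material is fed in.

    base + released group ⇌ salt, settled at all times (K1 = 14000 M⁻¹)
    starting material + partner + released group → target + 2 released group (k2 = 0.018 M⁻² min⁻¹)
    starting material + partner → target + released group (k3 = 5.6 × 10⁻⁵ M⁻¹ min⁻¹)
    partner → decomposed reagent (k4 = 3.5 × 10⁻⁴ min⁻¹)

all flasks: base 10.0 mM
- Tuesday's: starting material 0.50 M; partner 0.600 M (fed, over 40.0 h); time 40 h; all but partner at the start; partner goes in evenly over 40.0 h, the run ends at 40 h
- Friday's: starting material 0.50 M; partner 0.600 M; one stirred flow tank at steady state, fed with the mixture as stated, mean residence time 40 h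
- Wednesday's: starting material 0.50 M; partner 0.600 M; time 40 h; everything together in a closed stirred flask, run for 40 h
- Thursday's: starting material 0.50 M (fed, over 40.0 h); partner 0.600 M; time 40 h; all but starting material at the start; starting material goes in evenly over 40.0 h, the run ends at 40 h

- order of the set-ups by the amount of target at the outlet or at the end, in percent of the starting material put in, highest first (Tuesday's / Friday's / Wednesday's / Thursday's)
- amount of target at the outlet or at the end, in percent of the starting material put in, Tuesday's
- amount of target at the outlet or at the end, in percent of the starting material put in, Friday's
- amount of target at the outlet or at the end, in percent of the starting material put in, Wednesday's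
- amount of target at the outlet or at the end, in percent of the starting material put in, Thursday's

- the stated concentrations are those of everything mixed, before any reaction; amounts are the same in each set-up
- the feed brings no volume worth counting
- run time (Tuesday's): 40 h

At full charge the unassisted step runs at 1.01 mM h⁻¹. The assisted step, which needs free released group, overtakes it once that free amount reaches 3.11 mM. The base comes first, though: its binding strength times its concentration is 140, far above one, so released group goes to salt while free base lasts. Adding the base gives 13.1 mM, the released group the unassisted step has to make before the assisted step outruns it: the toll.

Two things slow the rate in Thursday's flask. The starting material climbs evenly from nothing, which averages a factor 0.5 over the feed. The partner decays with a half-life of 33.0 h, shorter than the feed, and its decay exponent over the feed is 0.840. Weighted towards the late hours, when the starting material is in, that gives a factor 0.583. So the unassisted step makes 11.8 mM by the end, less than the toll, and I commit to 2.35 % for Thursday's flask.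

The forecast gives 5.2 % for Tuesday's, 67.2 % for Friday's, 42 % for Wednesday's and 2.6 % for Thursday's, ranked Friday's > Wednesday's > Tuesday's > Thursday's. Its ground for the fed flasks is that “the two fed runs lose so much time to low concentrations that they barely get past the base”. Its Thursday's figure stands above mine.

The simulation ranks Friday's > Wednesday's > Tuesday's > Thursday's, with 67.1 % for Friday's, 39.1 % for Wednesday's, 5.12 % for Tuesday's and 2.56 % for Thursday's. Thursday's target at the end is 12.8 mM, below the toll of 13.1 mM. Left ten times as long, until 400 h, Thursday's flask has an unassisted total of 32.5 mM by my rate, above the toll, and it holds more target than that: 26.3 %, or 132 mM.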